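A ratio of 0.975 was where I began on your quick number: that was how much solid substrate maple had lost by 20.0 min, per unit of what birch had lost, although maple held 0.15 M of protic impurity against 0.10 M in birch.

| setting | birch | maple | flask |
|---|---|---|---|
| solid substrate | 0.20 M | 0.20 M | 0.20 M |
| solid reagent | 0.36 M | 0.36 M | 0.360 M |
| protic impurity | 0.10 M | 0.15 M | 0.200 M |
| remark | run made earlier | run made earlier |  |
| time |  |  | 15 min |

- birch (time / min: solid substrate / %, target / %): 1.33: 97.5, 0.9; 2.50: 96.1, 1.2; 5.00: 91.5, 4.9; 10.0: 81.3, 12.8; 20.0: 63.8, 29.0
- maple (time / min: solid substrate / %, target / %): 1.50: 97.6, 0.1; 5.00: 91.0, 3.5; 8.00: 85.2, 8.8; 12.0: 78.9, 15.9; 20.0: 64.7, 29.0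

(each reading ± 0.5 percentage points)

- percent here means solid substrate units held: one side product counts as two
- what is said of target includes solid product
- solid substrate, solid product, solid reagent is a solid; its amount is given per volume of the solution
- steps thought possible: solid substrate <-> dissolved substrate; dissolved substrate + partner -> target; solid product <-> target; solid substrate + target -> side product; solid reagent <-> partner; partner + protic impurity -> quenched reagent
- at the start none of the solid substrate is in solution
- at the start none of the solid reagent is in solution

* how much solid substrate the flask holds at 15 min, in percent of the solid substrate charged (only what is still solid)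
* how much target the flask holds at 15 min, in percent of the solid substrate charged
* concentration of partner at 15 min, in M

From that ratio I took the mean loss of the two runs and turned it into molar terms:

0.20 M × 35.8% ÷ 20.0 min = 0.00358 M/min

This is the dissolving rate, the molar amount of solid substrate leaving the solid each minute, and I assumed that it held steady, which is what is usually called zero-order behaviour. I then counted how much of one charge that rate turns over in the new flask, with its 0.200 M of protic impurity:

0.00358 M/min × 15 min ÷ 0.20 M = 0.268 of a charge

That left 73.2% as solid, and I committed to that figure. I put no figure of my own on target, though both runs had read it, and none on partner, which neither run had read. Your forecast gave 73% of solid substrate, 20% of target and 0.08 M of partner, the solid resting on a fall “with no visible dependence on impurity”, so on the solid we agreed.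

    solid substrate ⇌ dissolved substrate, rate k1*(cs1 - [dissolved substrate]) while solid is left; crystals form when [dissolved substrate] > cs1 (solubility = 0.0880 M, k = 7.40 × 10⁻⁴ /s)
    dissolved substrate + partner → target (k = 0.740 /M/s)
    solid product ⇌ target, rate k3*(cs3 - [target]) while solid is left; crystals form when [target] > cs3 (solubility = 19.0 mM, k = 0.0240 /s)
    solid substrate + target → side product (k = 5.00 × 10⁻⁴ /M/s)
    solid reagent ⇌ partner, rate k5*(cs5 - [partner]) while solid is left; crystals form when [partner] > cs5 (solubility = 0.130 M, k = 4.80 × 10⁻⁴ /s)
    partner + protic impurity → quenched reagent (k = 0.00430 /M/s)

The flask held 73.2% of solid substrate, 20.3% of target and 0.00669 M of partner, so the forecast's partner stood 12.0 times above it. At 15.0 min the flask was making partner at 0.979 times the rate at which it used it up. Its solid had left at 0.00357 M/min, against the dissolving rate of 0.00358 M/min. For the neighbour charged with 0.50 M of solid substrate, that rate counts 0.107 of a charge in 15 min and leaves 89.3%, and that neighbour held 88.9%.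

The earlier runs and the new flask are calculated for an exercise; scatter was added.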